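**Retrosynthetic overview**
1. Target 15 ⇒ γ-lactone 8 + 2,6-dimethoxyphenol 13: the syringyl C–C bond is made last by Friedel–Crafts attack of the phenol on the oxocarbenium ion of the half-reduced lactone.
2. Lactone 8 ⇒ keto acid 6 by ketone reduction and lactonisation; this oxolane ring is carried into the target.
3. Keto acid 6 ⇒ meso anhydride 5 + veratrole 2 by an enantioselective desymmetrising Friedel–Crafts acylation (new), which fixes the absolute configuration of both methyl-bearing carbons.
4. Anhydride 5 ⇒ cis-2,3-epoxybutane 3 + 2 CO by double ring-expansion carbonylation (oxirane → oxetan-2-one → oxolane-2,5-dione), which fixes the cis-dimethyl relationship.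
5. Arenes: 2 from catechol 1, 13 from resorcinol 9. Ring order: oxirane → β-lactone → anhydride (opened in step 3) → γ-lactone → oxolane.

Assumption: the sense of induction of the new catalyst in step 3 cannot be known in advance; the enantiomer of the acid that gives 6 is chosen by trial.

**Step 1**
Reactants: 1 catechol
Product: 2 veratrole (1,2-dimethoxybenzene)
Conditions: Me2SO4 (2.2 equiv), aq NaOH, 0 → 40 °C
Reagents that add atoms: dimethyl sulfate, COS(=O)(=O)OC
Why: double Williamson O-methylation of the catecholate; no stereocentre is involved.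

**Step 2**
Reactants: 3 cis-2,3-epoxybutane (meso)
Product: 5 cis-2,3-dimethylsuccinic anhydride (meso), via trans-3,4-dimethyloxetan-2-one 4 (not isolated)
Conditions: CO (60 bar), [(ClTPP)Al(THF)2][Co(CO)4] (1 mol %; ClTPP = meso-tetrakis(4-chlorophenyl)porphyrinato), 1,4-dioxane, 90 °C
Reagents that add atoms: carbon monoxide, [C-]#[O+]
Why: Lewis acid/cobaltate ring-expansion carbonylation, in which each CO insertion starts with SN2 opening by Co(CO)4− with inversion at one carbon, so the cis-epoxide gives the trans-β-lactone and then, by inversion at the other carbon, the cis (meso) anhydride.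

**Step 3**
Reactants: 5 cis-2,3-dimethylsuccinic anhydride; 2 veratrole
Product: 6 (2R,3S)-4-(3,4-dimethoxyphenyl)-2,3-dimethyl-4-oxobutanoic acid
Conditions: IDPi Brønsted acid (5 mol %, antipode giving 6; imidodiphosphorimidate HN[P(=NSO2CF3)(O,O'-binaphthyl)]2 built from two homochiral 3,3'-bis[3,5-bis(trifluoromethyl)phenyl]-BINOL units), anhydrous CH2Cl2, −40 → 0 °C
Reagents that add atoms: none
Why: Proposed new method: a catalytic enantioselective desymmetrising Friedel–Crafts acylation, in which the confined chiral acid protonates one carbonyl of the meso anhydride inside its pocket, the chiral counter-anion tells the two enantiotopic C=O groups apart, veratrole attacks through C4 (para to a methoxy group) at the C5 carbonyl next to the (4S) carbon, and opening of the anhydride ring with rearomatisation returns the proton to the catalyst and leaves the freed carboxyl group in the molecule, so the reaction is a 1:1 addition in which every atom of 5 and 2 ends up in 6; no bond at the methyl-bearing carbons is broken, so the relative configuration is kept and the choice of carbonyl sets both methyl stereocentres in the absolute sense; the closest known reactions are the racemic acid-catalysed Friedel–Crafts acylation of alkoxyarenes with anhydrides and the catalytic desymmetrisation of meso anhydrides by alcohols or arylzinc reagents.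

**Step 4**
Reactants: 6 (2R,3S)-4-(3,4-dimethoxyphenyl)-2,3-dimethyl-4-oxobutanoic acid
Product: 8 (3R,4S,5S)-5-(3,4-dimethoxyphenyl)-3,4-dimethyloxolan-2-one, via hydroxy acid 7 (not isolated)
Conditions: LiBH(s-Bu)3 (2.2 equiv), THF, −78 °C; then 2 M HCl, rt
Reagents that add atoms: none
Why: Felkin–Anh-controlled reduction of the aryl ketone by the bulky borohydride (hydride anti to the CH(CH3)CO2Li branch, methyl inside) gives the (4S) alcohol, and acid-promoted γ-lactonisation by acyl substitution (retention at the carbinol) closes the ring with the aryl trans to the neighbouring methyl.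

**Step 5**
Reactants: 9 resorcinol
Product: 10 1,3-dimethoxybenzene
Conditions: Me2SO4 (2.2 equiv), aq NaOH, 0 → 40 °C
Reagents that add atoms: dimethyl sulfate, COS(=O)(=O)OC
Why: double Williamson O-methylation under aqueous hydroxide, where C-methylation of resorcinol is negligible.

**Step 6**
Reactants: 10 1,3-dimethoxybenzene
Product: 13 2,6-dimethoxyphenol, via 2,6-dimethoxyphenyllithium 11 (not isolated), via lithium aryltrimethoxyborate 12 (not isolated)
Conditions: n-BuLi, THF, 0 °C → rt; B(OMe)3, −78 °C → rt; AcOH, 30% H2O2, 0 °C → rt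
Reagents that add atoms: hydrogen peroxide, OO
Why: directed ortho-metalation at C2 between the two methoxy groups, borylation of the aryllithium and boronate oxidation (aryl migration from boron to oxygen) give the phenol.

**Step 7**
Reactants: 8 (3R,4S,5S)-5-(3,4-dimethoxyphenyl)-3,4-dimethyloxolan-2-one; 13 2,6-dimethoxyphenol
Product: 15 4-[(2R,3R,4S,5S)-5-(3,4-dimethoxyphenyl)-3,4-dimethyloxolan-2-yl]-2,6-dimethoxyphenol, via aluminium lactolate 14 (not isolated)
Conditions: i-Bu2AlH (1.1 equiv), CH2Cl2, −78 °C; then the phenol in slight excess, BF3·OEt2 (2 equiv), −78 → 0 °C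
Reagents that add atoms: none
Why: half-reduction of the lactone, BF3-induced ionisation to the five-membered oxocarbenium ion and Friedel–Crafts attack by the carbon para to the phenol OH, anti to the adjacent methyl, set the last stereocentre (2R), and reversible benzylic ionisation under the Lewis acid holds the product at the thermodynamic isomer with each aryl trans to its neighbouring methyl.

**Compound list**
1 | catechol (benzene-1,2-diol) | Oc1ccccc1O | starting material
2 | veratrole (1,2-dimethoxybenzene) | COc1ccccc1OC | intermediate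
3 | cis-2,3-epoxybutane, (2R,3S)-2,3-dimethyloxirane (meso) | C[C@@H]1O[C@@H]1C | starting material
4 | trans-3,4-dimethyloxetan-2-one (racemate; (3S,4S) enantiomer drawn) | C[C@@H]1OC(=O)[C@H]1C | intermediate (not isolated)
5 | cis-2,3-dimethylsuccinic anhydride, (3R,4S)-3,4-dimethyloxolane-2,5-dione (meso) | C[C@@H]1[C@H](C)C(=O)OC1=O | intermediate
6 | (2R,3S)-4-(3,4-dimethoxyphenyl)-2,3-dimethyl-4-oxobutanoic acid | COc1ccc(C(=O)[C@@H](C)[C@@H](C)C(=O)O)cc1OC | intermediate
7 | (2R,3S,4S)-4-(3,4-dimethoxyphenyl)-4-hydroxy-2,3-dimethylbutanoic acid | COc1ccc([C@@H](O)[C@@H](C)[C@@H](C)C(=O)O)cc1OC | intermediate (not isolated)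
8 | (3R,4S,5S)-5-(3,4-dimethoxyphenyl)-3,4-dimethyloxolan-2-one (3,4-cis, 4,5-trans) | COc1ccc([C@H]2OC(=O)[C@H](C)[C@@H]2C)cc1OC | intermediate
9 | resorcinol (benzene-1,3-diol) | Oc1cccc(O)c1 | starting material
10 | 1,3-dimethoxybenzene | COc1cccc(OC)c1 | intermediate
11 | 2,6-dimethoxyphenyllithium | [Li]c1c(OC)cccc1OC | intermediate (not isolated)
12 | lithium trimethoxy(2,6-dimethoxyphenyl)borate | [Li+].CO[B-](OC)(OC)c1c(OC)cccc1OC | intermediate (not isolated)
13 | 2,6-dimethoxyphenol | COc1cccc(OC)c1O | intermediate
14 | diisobutylaluminium (3R,4S,5S)-5-(3,4-dimethoxyphenyl)-3,4-dimethyloxolan-2-olate (anomer mixture) | COc1ccc([C@H]2OC(O[Al](CC(C)C)CC(C)C)[C@H](C)[C@@H]2C)cc1OC | intermediate (not isolated)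
15 | 4-[(2R,3R,4S,5S)-5-(3,4-dimethoxyphenyl)-3,4-dimethyloxolan-2-yl]-2,6-dimethoxyphenol | COc1ccc([C@H]2O[C@@H](c3cc(OC)c(O)c(OC)c3)[C@H](C)[C@@H]2C)cc1OC | target

**Step count and risk**
Total step count: 7. Longest linear sequence: 4 steps (3 → 5 → 6 → 8 → 15, steps 2, 3, 4 and 7).

Steps most likely to fail:

Step 3 (the proposed new reaction). The chiral acid may be too weak to drive the acylation at low temperature, the enantioselectivity is untested, and acid could epimerise the carbon next to the new ketone. The fallback is known chemistry; it sets out from 2 (and uses 5) and comes back at 6. Bromination of 2 (NBS, MeCN) gives 4-bromo-1,2-dimethoxybenzene F1. Bromine–lithium exchange (n-BuLi, THF, −78 °C) gives 3,4-dimethoxyphenyllithium F2, which Zn(OTf)2 turns into (3,4-dimethoxyphenyl)zinc triflate F3. F3 and 5 with [Rh(cod)Cl]2 (cod = 1,5-cyclooctadiene) and a TADDOL-derived dimethylphosphoramidite ligand in THF/DMF at 50 °C, then aqueous HCl, give 6 by the established rhodium-catalysed arylzinc desymmetrisation of meso succinic anhydrides. This costs one more isolated step, because the lithium and zinc reagents are made and used in the same flask as the coupling.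

Step 4. Substrate control at the new carbinol may be modest, and the lithium carboxylate may reduce sluggishly. The fallback sets out from 6 and comes back at 8. Esterification (Me3SiCHN2, MeOH/toluene) gives methyl (2R,3S)-4-(3,4-dimethoxyphenyl)-2,3-dimethyl-4-oxobutanoate F4. Reagent-controlled Corey–Bakshi–Shibata reduction (BH3·SMe2, Me-CBS oxazaborolidine, i.e. 1-methyl-3,3-diphenyltetrahydro-1H,3H-pyrrolo[1,2-c][1,3,2]oxazaborole, of the appropriate hand for the (4S) alcohol, THF, −20 °C) gives methyl (2R,3S,4S)-4-(3,4-dimethoxyphenyl)-4-hydroxy-2,3-dimethylbutanoate F5. TsOH in toluene closes F5 to 8.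

Step 7. The one-pot reduction and arylation may give O-arylation, double arylation through ring opening, or aryltetralin formation from the opened benzylic cation.

**Further compounds**
F1 | step 3 | 4-bromo-1,2-dimethoxybenzene | COc1ccc(Br)cc1OC
F2 | step 3 | 3,4-dimethoxyphenyllithium | [Li]c1ccc(OC)c(OC)c1
F3 | step 3 | (3,4-dimethoxyphenyl)zinc triflate | COc1ccc([Zn]OS(=O)(=O)C(F)(F)F)cc1OC
F4 | step 4 | methyl (2R,3S)-4-(3,4-dimethoxyphenyl)-2,3-dimethyl-4-oxobutanoate | COc1ccc(C(=O)[C@@H](C)[C@@H](C)C(=O)OC)cc1OC
F5 | step 4 | methyl (2R,3S,4S)-4-(3,4-dimethoxyphenyl)-4-hydroxy-2,3-dimethylbutanoate | COc1ccc([C@@H](O)[C@@H](C)[C@@H](C)C(=O)OC)cc1OC
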